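**Retrosynthetic overview**

1. Target 20 is released from 19 by acidolysis; the diaryl ether bond (isocoumarin C8–O–ring A) is cut to phenol 14 and aryl iodide 18, joined by a copper-mediated Ullmann coupling.
2. Lactone ring C of 14 (O2–C1 bond) comes from ketone 13 by enol-O transacylation, which opens the acetonide and frees the C8 hydroxyl; iodide 18 comes from the same arene 11 by MOM protection, iodination and alkoxide opening of the dioxinone.
3. The route rests on ring B (C4a, C5, C6, C7, C8, C8a): oxygen on C6 and C8, carbon on C8a (C1) and C4a (C4), the alternating pattern of a folded polyketide chain, with the C8 oxygen and the C1 carboxyl held together as a 1,3-dioxin-4-one; ring A repeats this pattern, so benzodioxinone 11 serves both halves.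
4. Arene 11 comes from open-chain diketo-dioxinone 9 by aldol closure of C8a–C4a and dehydration; 9 comes from the dianion of keto-dioxinone 7 and Weinreb amide 3 (crossed Claisen), 7 from 4 and 5, and 3 from 1.
5. Ring order: the carbocycle (ring B, and the same arene as ring A) first, then lactone ring C, then the ether link, then deprotection.

Key step: step 5

Remark: ring B and ring C carry isocoumarin numbering (C1 lactone carbonyl, O2, C3, C4, C4a, C5 to C8, C8a), ring A is the benzoic acid ring, and the target has no stereocentre, so no step has to set or keep configuration.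

**Route**

Step 1
Reactants: 1 methyl 3-oxooctanoate
Product: 2 methyl 2-(2-pentyl-1,3-dioxolan-2-yl)acetate
Conditions: HOCH2CH2OH, p-TsOH·H2O (cat.), toluene, reflux, Dean–Stark trap
Reagents that add atoms: ethylene glycol, OCCO
Why: Acid-catalysed ketalization of the ketone of a β-keto ester with azeotropic removal of water is a standard dioxolane formation that leaves the ester untouched.

Step 2
Reactants: 2 methyl 2-(2-pentyl-1,3-dioxolan-2-yl)acetate
Product: 3 N-methoxy-N-methyl-2-(2-pentyl-1,3-dioxolan-2-yl)acetamide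
Conditions: MeNH(OMe)·HCl (1.5 equiv), i-PrMgCl (3 equiv), THF, −20 to 0 °C
Reagents that add atoms: N,O-dimethylhydroxylamine hydrochloride, CNOC.Cl
Why: Aminolysis of a methyl ester by the chloromagnesium amide of N,O-dimethylhydroxylamine (Weinreb amide formation) is reliable for unhindered esters, and the ketal is inert to the basic medium.

Step 3
Reactants: 4 2,2,6-trimethyl-4H-1,3-dioxin-4-one; 5 acetyl chloride
Product: 7 2,2-dimethyl-6-(2-oxopropyl)-4H-1,3-dioxin-4-one, via lithium dienolate 6 (not isolated)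
Conditions: LiN(SiMe3)2 (2 equiv), 4 (2 equiv), THF, −78 °C; AcCl (1 equiv), −78 °C; aq. NH4Cl
Reagents that add atoms: none
Why: Deprotonation of the C6 methyl group gives the extended dienolate, which is C-acylated at its terminal carbon by acetyl chloride (vinylogous Claisen-type acylation), the second equivalent of enolate taking up the proton of the more acidic product.

Step 4
Reactants: 7 2,2-dimethyl-6-(2-oxopropyl)-4H-1,3-dioxin-4-one; 3 N-methoxy-N-methyl-2-(2-pentyl-1,3-dioxolan-2-yl)acetamide
Product: 9 2,2-dimethyl-6-[2,4-dioxo-5-(2-pentyl-1,3-dioxolan-2-yl)pentyl]-4H-1,3-dioxin-4-one, via dilithium dianion 8 (not isolated)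
Conditions: LiN(i-Pr)2 (2.2 equiv), THF, −78 °C; 3 (0.9 equiv), −78 to −30 °C; aq. NH4Cl; crude 9 used at once
Reagents that add atoms: none
Why: In this crossed Claisen condensation the last-formed, methyl-derived enolate carbon of the dianion is its most nucleophilic site and adds to the Weinreb amide to give a chelated tetrahedral adduct that collapses only on work-up, so the 1,3-diketone forms without over-addition.

Step 5
Reactants: 9 2,2-dimethyl-6-[2,4-dioxo-5-(2-pentyl-1,3-dioxolan-2-yl)pentyl]-4H-1,3-dioxin-4-one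
Product: 11 7-hydroxy-2,2-dimethyl-5-[(2-pentyl-1,3-dioxolan-2-yl)methyl]-4H-1,3-benzodioxin-4-one, via cyclic aldol adduct 10 (not isolated)
Conditions: Et3N (3 equiv), CH2Cl2, rt
Reagents that add atoms: none
Why: Et3N removes a proton from the doubly activated CH2 between the dioxinone and the neighbouring ketone, and the extended enolate attacks the distal ketone (the future C4a) through the dioxinone α-carbon (the future C8a), an intramolecular aldol addition that forms the C8a–C4a bond and gives carbinol 10. E1cB loss of water and enolization of the remaining ring ketone then give the phenol, and the gain of aromaticity makes the sequence irreversible. The closest known reaction type is the amine-mediated cycloaromatization of 6-(2,4-dioxoalkyl)-1,3-dioxin-4-ones to 7-hydroxybenzodioxinones, the biomimetic resorcylate synthesis. Ring B closes in a 6-(enolexo)-exo-trig mode. No stereocentre remains, because the carbinol carbon of racemic 10 becomes an arene carbon. The step needs site selectivity among several enolizable positions: the dioxolane removes the C3 carbonyl as an acceptor so the alternative aldol from C7 cannot occur, the dioxinone carbonyl is too weak an electrophile for a Claisen closure under amine base, and the acetonide leaves only the C6 hydroxyl free in 11.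

Step 6
Reactants: 11 7-hydroxy-2,2-dimethyl-5-[(2-pentyl-1,3-dioxolan-2-yl)methyl]-4H-1,3-benzodioxin-4-one
Product: 12 7-methoxy-2,2-dimethyl-5-[(2-pentyl-1,3-dioxolan-2-yl)methyl]-4H-1,3-benzodioxin-4-one
Conditions: MeI, K2CO3, acetone, 50 °C
Reagents that add atoms: iodomethane, CI
Why: Williamson O-methylation of the only free phenol (the C6 oxygen of the isocoumarin), the C8 oxygen being locked in the acetonide.

Step 7
Reactants: 12 7-methoxy-2,2-dimethyl-5-[(2-pentyl-1,3-dioxolan-2-yl)methyl]-4H-1,3-benzodioxin-4-one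
Product: 13 7-methoxy-2,2-dimethyl-5-(2-oxoheptyl)-4H-1,3-benzodioxin-4-one
Conditions: 2 M HCl (aq), THF, rt
Reagents that add atoms: water, O
Why: Acid-catalysed hydrolysis of the dioxolane (acetal hydrolysis) frees the C3 ketone, while the benzodioxinone acetonide, which is itself made under strong acid, survives dilute aqueous acid.

Step 8
Reactants: 13 7-methoxy-2,2-dimethyl-5-(2-oxoheptyl)-4H-1,3-benzodioxin-4-one
Product: 14 8-hydroxy-6-methoxy-3-pentyl-1H-isochromen-1-one
Conditions: DBU (1.5 equiv), toluene, rt to 50 °C; 1 M HCl wash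
Reagents that add atoms: none
Why: DBU enolizes the benzylic ketone towards the ring, and the enolate oxygen attacks the dioxinone carbonyl in a 6-exo-trig transacylation (enol lactonization) that expels the acetonide as acetone and frees the C8 phenol, C-acylation from this enolate being geometrically impossible.

Step 9
Reactants: 11 7-hydroxy-2,2-dimethyl-5-[(2-pentyl-1,3-dioxolan-2-yl)methyl]-4H-1,3-benzodioxin-4-one
Product: 15 7-(methoxymethoxy)-2,2-dimethyl-5-[(2-pentyl-1,3-dioxolan-2-yl)methyl]-4H-1,3-benzodioxin-4-one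
Conditions: MOMCl, i-Pr2NEt, CH2Cl2, 0 °C to rt
Reagents that add atoms: chloromethyl methyl ether, COCCl
Why: O-alkylation of the acidic phenol with MOMCl under amine base gives an acid-labile acetal ether that tolerates the later basic and copper-mediated steps.

Step 10
Reactants: 15 7-(methoxymethoxy)-2,2-dimethyl-5-[(2-pentyl-1,3-dioxolan-2-yl)methyl]-4H-1,3-benzodioxin-4-one
Product: 16 6-iodo-7-(methoxymethoxy)-2,2-dimethyl-5-[(2-pentyl-1,3-dioxolan-2-yl)methyl]-4H-1,3-benzodioxin-4-one
Conditions: NIS, CF3CO2H (10 mol%), MeCN, 0 °C to rt, dark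
Reagents that add atoms: N-iodosuccinimide, O=C1CCC(=O)N1I
Why: Electrophilic aromatic iodination of a resorcinol-type diether should occur ortho to one oxygen and para to the other (C6, next to the side chain) rather than between the two oxygens, as in halogenation of 3,5-dialkoxyalkylbenzenes and 2,4-dialkoxy-6-alkylbenzoates.

Step 11
Reactants: 16 6-iodo-7-(methoxymethoxy)-2,2-dimethyl-5-[(2-pentyl-1,3-dioxolan-2-yl)methyl]-4H-1,3-benzodioxin-4-one
Product: 17 4-methoxybenzyl 6-hydroxy-3-iodo-4-(methoxymethoxy)-2-[(2-pentyl-1,3-dioxolan-2-yl)methyl]benzoate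
Conditions: 4-MeOC6H4CH2OH (2 equiv), NaH (2 equiv), THF, 0 °C to rt; aq. NH4Cl
Reagents that add atoms: 4-methoxybenzyl alcohol, COc1ccc(CO)cc1
Why: Alkoxide addition to the carbonyl of a 2,2-dimethylbenzodioxinone and collapse with loss of acetone (transesterification) is the standard conversion of these acetonides into salicylate esters, and with the ketone still ketalized no enolate can intercept the carbonyl.

Step 12
Reactants: 17 4-methoxybenzyl 6-hydroxy-3-iodo-4-(methoxymethoxy)-2-[(2-pentyl-1,3-dioxolan-2-yl)methyl]benzoate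
Product: 18 4-methoxybenzyl 3-iodo-4,6-bis(methoxymethoxy)-2-[(2-pentyl-1,3-dioxolan-2-yl)methyl]benzoate
Conditions: NaH, MOMCl, DMF, 0 °C to rt
Reagents that add atoms: chloromethyl methyl ether, COCCl
Why: Williamson-type O-alkylation of the sodium phenoxide in a dipolar solvent overcomes the hydrogen bond to the ester and caps the last phenol of ring A, so that 14 is the only phenol in the coupling.

Step 13
Reactants: 14 8-hydroxy-6-methoxy-3-pentyl-1H-isochromen-1-one; 18 4-methoxybenzyl 3-iodo-4,6-bis(methoxymethoxy)-2-[(2-pentyl-1,3-dioxolan-2-yl)methyl]benzoate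
Product: 19 4-methoxybenzyl 3-[(6-methoxy-1-oxo-3-pentyl-1H-isochromen-8-yl)oxy]-4,6-bis(methoxymethoxy)-2-[(2-pentyl-1,3-dioxolan-2-yl)methyl]benzoate
Conditions: 14 (1.5 equiv), CuI (30 mol%), picolinic acid (60 mol%), K3PO4, 4 Å MS, DMSO, 90 °C
Reagents that add atoms: none
Why: In this Ullmann-type diaryl ether synthesis the picolinate-ligated copper phenoxide of 14 should couple with the aryl iodide in a ligand system suited to ortho-substituted partners, the neighbouring methoxymethoxy oxygen can assist copper delivery, and the acetals, the hindered ester and the lactone tolerate anhydrous K3PO4.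

Step 14
Reactants: 19 4-methoxybenzyl 3-[(6-methoxy-1-oxo-3-pentyl-1H-isochromen-8-yl)oxy]-4,6-bis(methoxymethoxy)-2-[(2-pentyl-1,3-dioxolan-2-yl)methyl]benzoate
Product: 20 beta-collatolic acid, 4,6-dihydroxy-3-[(6-methoxy-1-oxo-3-pentyl-1H-isochromen-8-yl)oxy]-2-(2-oxoheptyl)benzoic acid
Conditions: CF3CO2H/CH2Cl2/H2O (10:10:1), 1,3-dimethoxybenzene (10 equiv), 0 °C to rt
Reagents that add atoms: water, O
Why: In this global acidolysis the 4-methoxybenzyl ester ionizes (SN1) and its cation is trapped by 1,3-dimethoxybenzene, the two methoxymethyl ethers and the dioxolane are hydrolysed as acetals, and the isocoumarin, the methyl ether and the diaryl ether are stable to aqueous CF3CO2H at room temperature.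

**Compound list**

1 | methyl 3-oxooctanoate | CCCCCC(=O)CC(=O)OC | starting material
2 | methyl 2-(2-pentyl-1,3-dioxolan-2-yl)acetate | CCCCCC1(CC(=O)OC)OCCO1 | intermediate
3 | N-methoxy-N-methyl-2-(2-pentyl-1,3-dioxolan-2-yl)acetamide | CCCCCC1(CC(=O)N(C)OC)OCCO1 | intermediate
4 | 2,2,6-trimethyl-4H-1,3-dioxin-4-one | CC1=CC(=O)OC(C)(C)O1 | starting material
5 | acetyl chloride | CC(Cl)=O | starting material
6 | lithium dienolate of 4 (lithium 2,2-dimethyl-6-methylidene-6H-1,3-dioxin-4-olate) | [Li+].C=C1C=C([O-])OC(C)(C)O1 | intermediate (not isolated)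
7 | 2,2-dimethyl-6-(2-oxopropyl)-4H-1,3-dioxin-4-one | CC(=O)CC1=CC(=O)OC(C)(C)O1 | intermediate
8 | dilithium dianion of 7 (bis-enolate, deprotonated at the ring-side CH2 and at the methyl group) | [Li+].[Li+].C=C([O-])C=C1C=C([O-])OC(C)(C)O1 | intermediate (not isolated)
9 | 2,2-dimethyl-6-[2,4-dioxo-5-(2-pentyl-1,3-dioxolan-2-yl)pentyl]-4H-1,3-dioxin-4-one | CCCCCC1(CC(=O)CC(=O)CC2=CC(=O)OC(C)(C)O2)OCCO1 | intermediate
10 | 5-hydroxy-2,2-dimethyl-5-[(2-pentyl-1,3-dioxolan-2-yl)methyl]-5,6-dihydro-4H-1,3-benzodioxine-4,7(8H)-dione (racemic at the carbinol carbon) | CCCCCC1(CC2(O)CC(=O)CC3=C2C(=O)OC(C)(C)O3)OCCO1 | intermediate (not isolated)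
11 | 7-hydroxy-2,2-dimethyl-5-[(2-pentyl-1,3-dioxolan-2-yl)methyl]-4H-1,3-benzodioxin-4-one | CCCCCC1(Cc2cc(O)cc3OC(C)(C)OC(=O)c23)OCCO1 | intermediate
12 | 7-methoxy-2,2-dimethyl-5-[(2-pentyl-1,3-dioxolan-2-yl)methyl]-4H-1,3-benzodioxin-4-one | CCCCCC1(Cc2cc(OC)cc3OC(C)(C)OC(=O)c23)OCCO1 | intermediate
13 | 7-methoxy-2,2-dimethyl-5-(2-oxoheptyl)-4H-1,3-benzodioxin-4-one | CCCCCC(=O)Cc1cc(OC)cc2OC(C)(C)OC(=O)c12 | intermediate
14 | 8-hydroxy-6-methoxy-3-pentyl-1H-isochromen-1-one | CCCCCc1cc2cc(OC)cc(O)c2c(=O)o1 | intermediate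
15 | 7-(methoxymethoxy)-2,2-dimethyl-5-[(2-pentyl-1,3-dioxolan-2-yl)methyl]-4H-1,3-benzodioxin-4-one | CCCCCC1(Cc2cc(OCOC)cc3OC(C)(C)OC(=O)c23)OCCO1 | intermediate
16 | 6-iodo-7-(methoxymethoxy)-2,2-dimethyl-5-[(2-pentyl-1,3-dioxolan-2-yl)methyl]-4H-1,3-benzodioxin-4-one | CCCCCC1(Cc2c(I)c(OCOC)cc3OC(C)(C)OC(=O)c23)OCCO1 | intermediate
17 | 4-methoxybenzyl 6-hydroxy-3-iodo-4-(methoxymethoxy)-2-[(2-pentyl-1,3-dioxolan-2-yl)methyl]benzoate | CCCCCC1(Cc2c(I)c(OCOC)cc(O)c2C(=O)OCc2ccc(OC)cc2)OCCO1 | intermediate
18 | 4-methoxybenzyl 3-iodo-4,6-bis(methoxymethoxy)-2-[(2-pentyl-1,3-dioxolan-2-yl)methyl]benzoate | CCCCCC1(Cc2c(I)c(OCOC)cc(OCOC)c2C(=O)OCc2ccc(OC)cc2)OCCO1 | intermediate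
19 | 4-methoxybenzyl 3-[(6-methoxy-1-oxo-3-pentyl-1H-isochromen-8-yl)oxy]-4,6-bis(methoxymethoxy)-2-[(2-pentyl-1,3-dioxolan-2-yl)methyl]benzoate | CCCCCC1(Cc2c(Oc3cc(OC)cc4cc(CCCCC)oc(=O)c34)c(OCOC)cc(OCOC)c2C(=O)OCc2ccc(OC)cc2)OCCO1 | intermediate
20 | beta-collatolic acid, 4,6-dihydroxy-3-[(6-methoxy-1-oxo-3-pentyl-1H-isochromen-8-yl)oxy]-2-(2-oxoheptyl)benzoic acid | CCCCCC(=O)Cc1c(Oc2cc(OC)cc3cc(CCCCC)oc(=O)c23)c(O)cc(O)c1C(=O)O | target

**Step count and risks**

Total step count: 14.
Longest linear sequence: 10 steps (steps 1, 2, 4, 5, 9, 10, 11, 12, 13, 14).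

Steps most likely to fail:

Step 13. Copper insertion into a C–I bond flanked by two ortho substituents on an electron-rich ring is slow, and the chelated, weakly nucleophilic phenoxide of 14 binds copper poorly. Reductive loss of iodine from 18, or attack of the phenoxide on the benzylic carbon of the ester, may therefore outrun ether formation. The fallback reverses the polarity of the union. It sets out from 18 and 14 and comes back at 19. Iodine–magnesium exchange on 18 (i-PrMgCl·LiCl, THF, −40 °C) should give the arylmagnesium chloride F1. Trapping with B(OMe)3 should give the dimethyl arylboronate F2, and oxidation in the same flask (H2O2, aq. NaHCO3, 0 °C) should give 4-methoxybenzyl 3-hydroxy-4,6-bis(methoxymethoxy)-2-[(2-pentyl-1,3-dioxolan-2-yl)methyl]benzoate F3. Phenol 14 is converted with Tf2O and pyridine in CH2Cl2 at 0 °C into 6-methoxy-1-oxo-3-pentyl-1H-isochromen-8-yl trifluoromethanesulfonate F4. Its C–O bond is activated by the ortho carbonyl. Palladium-catalysed C–O coupling of the electron-rich phenol F3 with F4 (Pd(OAc)2, t-BuXPhos, K3PO4, toluene, 100 °C) should then give 19.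

Step 10. The electrophile may attack C8 between the two ring oxygens, or attack twice, and the acid co-catalyst may erode the acetal groups, so the site selectivity of the iodination is at risk. The fallback lets a free phenol direct the halogen. It sets out from 15 and comes back at 17. Opening the dioxinone of 15 with sodium 4-methoxybenzyl oxide (4-MeOC6H4CH2OH, NaH, THF, 0 °C to rt) should give 4-methoxybenzyl 2-hydroxy-4-(methoxymethoxy)-6-[(2-pentyl-1,3-dioxolan-2-yl)methyl]benzoate F5. Salicylate esters are halogenated para to the chelated hydroxyl, here also ortho to the methoxymethoxy group and next to the side chain. Iodination of F5 with benzyltrimethylammonium dichloroiodate and NaHCO3 in CH2Cl2/MeOH at rt is acid-free and leaves the anisole ring of the ester alone, and should give 17.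

Step 14. The 4-methoxybenzyl and methoxymethyl cations may be recaptured by the freed resorcinol ring. The ring A keto acid may also close to its lactol or enol lactone, or lose CO2 on long exposure to strong acid. The fallback removes the groups in two orthogonal stages. It sets out from 19 and comes back at 20. Hydrogenolysis of the benzylic ester (H2 at 1 atm, Pd/C, EtOAc, rt, stopped as soon as 19 is consumed so that the C3–C4 double bond of the isocoumarin is kept) should give 3-[(6-methoxy-1-oxo-3-pentyl-1H-isochromen-8-yl)oxy]-4,6-bis(methoxymethoxy)-2-[(2-pentyl-1,3-dioxolan-2-yl)methyl]benzoic acid F6 without any benzylic cation. Hydrolysis of the three acetals of F6 with 2 M HCl (aq) in THF at 40 °C, where formaldehyde stays hydrated in the aqueous phase, should give 20.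

**Further compounds**

F1 | step 13 | chloromagnesium aryl derived from 18 (MgCl in place of iodine) | CCCCCC1(Cc2c([Mg]Cl)c(OCOC)cc(OCOC)c2C(=O)OCc2ccc(OC)cc2)OCCO1
F2 | step 13 | 4-methoxybenzyl 3-(dimethoxyboranyl)-4,6-bis(methoxymethoxy)-2-[(2-pentyl-1,3-dioxolan-2-yl)methyl]benzoate | CCCCCC1(Cc2c(B(OC)OC)c(OCOC)cc(OCOC)c2C(=O)OCc2ccc(OC)cc2)OCCO1
F3 | step 13 | 4-methoxybenzyl 3-hydroxy-4,6-bis(methoxymethoxy)-2-[(2-pentyl-1,3-dioxolan-2-yl)methyl]benzoate | CCCCCC1(Cc2c(O)c(OCOC)cc(OCOC)c2C(=O)OCc2ccc(OC)cc2)OCCO1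
F4 | step 13 | 6-methoxy-1-oxo-3-pentyl-1H-isochromen-8-yl trifluoromethanesulfonate | CCCCCc1cc2cc(OC)cc(OS(=O)(=O)C(F)(F)F)c2c(=O)o1
F5 | step 10 | 4-methoxybenzyl 2-hydroxy-4-(methoxymethoxy)-6-[(2-pentyl-1,3-dioxolan-2-yl)methyl]benzoate | CCCCCC1(Cc2cc(OCOC)cc(O)c2C(=O)OCc2ccc(OC)cc2)OCCO1
F6 | step 14 | 3-[(6-methoxy-1-oxo-3-pentyl-1H-isochromen-8-yl)oxy]-4,6-bis(methoxymethoxy)-2-[(2-pentyl-1,3-dioxolan-2-yl)methyl]benzoic acid | CCCCCC1(Cc2c(Oc3cc(OC)cc4cc(CCCCC)oc(=O)c34)c(OCOC)cc(OCOC)c2C(=O)O)OCCO1
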